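Ring B of the target (eudesmane numbering, C5–C10) is a 2-isopropylidenecyclohexanone: C7=C11 beside the C8 ketone. This unit is one oxidation and one alkene shift away from a 2-isopropenylcyclohexanol, so C7–C8 is disconnected by an intramolecular carbonyl-ene reaction. In one operation a Lewis-acid-activated C8 aldehyde is attacked by C7 of a prenyl group with hydrogen transfer from a C11 methyl; this closes ring B, makes the last skeletal bond and leaves O8 and a C11 alkene for adjustment. The precursor is a ring A enone (C3=O, C4=C5) carrying the prenyl chain on C5 and a CH2CHO arm (C9, C8) on the quaternary C10, whose configuration is already set.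

Key step: step 9

Remarks on the chemistry
- Numbering: bicyclic compounds carry eudesmane names (ring A = C1–C5, C10; ring B = C5–C10; C11–C13 on C7; C14 on C10; C15 on C4). β is the face of the C10 methyl; "eudesm-" implies 10β-CH3 and, where C7 is sp3, the 7β side chain. The target is 4α-acetoxy-3β-angeloyloxy-5α-eudesm-7(11)-en-8-one, (3S,4S,5R,10R).
- Assumption: the PHOX ligand is taken to induce in step 4 in the same sense as in the parent case (S ligand gives (S)-2-allyl-2-methylcyclohexanone), so the R ligand is used for (R)-9; if the sense is reversed, the other ligand enantiomer is used and nothing else changes.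
- Design points:
  - The C8 aldehyde is enolisable (C9 carries two hydrogens). It is therefore kept as a dimethyl acetal until the mild acid step that also creates the enone, and the ene step uses a proton-scavenging Lewis acid.
  - Prenyl Grignard reagents react mainly through their tertiary terminus. The C5 chain is therefore introduced as allyl and turned into prenyl by cross-metathesis.
  - The vinylogous ester is the methyl ether, so acetal formation in methanol cannot scramble it.
  - Compounds 10 and 14 are epimer mixtures at a carbinol carbon that disappears within the same step.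

Step 1
Reactants: 1 2-methylcyclohexane-1,3-dione
Product: 2 3-methoxy-2-methylcyclohex-2-en-1-one
Conditions: HC(OMe)3, MeOH, TsOH·H2O (cat.), rt → 50 °C
Reagents that add atoms: trimethyl orthoformate (COC(OC)OC); methanol (CO)
Why: Acid-catalysed enol etherification of a symmetric cyclic 1,3-dione, with the orthoformate taking up the water, can give only one vinylogous ester.

Step 2
Reactants: 2 3-methoxy-2-methylcyclohex-2-en-1-one; 3 iodomethane
Product: 5 racemic 3-methoxy-2,6-dimethylcyclohex-2-en-1-one, via lithium dienolate 4 (not isolated)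
Conditions: LDA (1.05 equiv), THF, −78 °C; MeI, −78 → 0 °C
Reagents that add atoms: iodomethane (CI)
Why: Kinetic α′-deprotonation of the vinylogous ester at C6 (the future C10) followed by SN2 methylation is the alkylation half of the Stork–Danheiser protocol; the centre is racemic here and is set in step 4.

Step 3
Reactants: 5 racemic 3-methoxy-2,6-dimethylcyclohex-2-en-1-one; 6 allyl chloroformate
Product: 8 allyl 5-methoxy-2,6-dimethylcyclohexa-1,5-dien-1-yl carbonate, via lithium dienolate 7 (not isolated)
Conditions: LDA, TMEDA, THF, −78 °C; ClCO2CH2CH=CH2, −78 °C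
Reagents that add atoms: allyl chloroformate (C=CCOC(=O)Cl)
Why: The only enolisable α′ position gives a single fully substituted lithium dienolate, which the hard chloroformate should acylate on oxygen in the presence of TMEDA (enol carbonate formation).

Step 4
Reactants: 8 allyl 5-methoxy-2,6-dimethylcyclohexa-1,5-dien-1-yl carbonate
Product: 9 (6R)-3-methoxy-2,6-dimethyl-6-(prop-2-en-1-yl)cyclohex-2-en-1-one
Conditions: Pd2(dba)3 (2.5 mol%), (R)-t-BuPHOX (6.25 mol%), toluene, 30 °C
Reagents that add atoms: none
Why: In this Pd-catalysed decarboxylative asymmetric allylic alkylation (Tsuji–Trost type) ionisation and loss of CO2 give a π-allyl-palladium enolate that recombines at carbon, and the chiral PHOX ligand selects the enolate face so that the quaternary C10 should form as R (methyl β in the target).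

Step 5
Reactants: 9 (6R)-3-methoxy-2,6-dimethyl-6-(prop-2-en-1-yl)cyclohex-2-en-1-one
Product: 11 2-[(1R)-4-methoxy-1,3-dimethyl-2-oxocyclohex-3-en-1-yl]acetaldehyde, via vicinal diol 10 (not isolated)
Conditions: OsO4 (2 mol%), NaIO4 (4 equiv), 2,6-lutidine, dioxane/H2O 3:1, rt
Reagents that add atoms: osmium tetroxide (O=[Os](=O)(=O)=O); sodium periodate ([Na+].[O-]I(=O)(=O)=O); water (O)
Why: In this Lemieux–Johnson cleavage the monosubstituted alkene is dihydroxylated much faster than the tetrasubstituted push–pull double bond of the vinylogous ester, and periodate cuts the diol to the C8 aldehyde with loss of one carbon.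

Step 6
Reactants: 11 2-[(1R)-4-methoxy-1,3-dimethyl-2-oxocyclohex-3-en-1-yl]acetaldehyde
Product: 12 (6R)-6-(2,2-dimethoxyethyl)-3-methoxy-2,6-dimethylcyclohex-2-en-1-one
Conditions: HC(OMe)3, MeOH, PPTS (cat.), rt
Reagents that add atoms: trimethyl orthoformate (COC(OC)OC); methanol (CO)
Why: Acid-catalysed acetalisation protects the unhindered aldehyde, while the vinylogous ester carbonyl is too unreactive to ketalise and exchange of its methoxy group with the solvent is degenerate.

Step 7
Reactants: 12 (6R)-6-(2,2-dimethoxyethyl)-3-methoxy-2,6-dimethylcyclohex-2-en-1-one; 13 allylmagnesium bromide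
Product: 15 2-[(1R)-1,3-dimethyl-4-oxo-2-(prop-2-en-1-yl)cyclohex-2-en-1-yl]acetaldehyde, via tertiary carbinol 14 (not isolated)
Conditions: allylMgBr (1.5 equiv), THF, −78 → 0 °C; then 1 M aq. HCl, THF, 0 °C → rt
Reagents that add atoms: allylmagnesium bromide (C=CC[Mg]Br); water (O)
Why: In this Stork–Danheiser transposition the allyl Grignard reagent, which is reactive enough for the neopentyl carbonyl and has two identical termini, adds 1,2, and aqueous acid then ionises the allylic carbinol, hydrolyses the enol ether to the transposed enone and opens the dimethyl acetal in the same operation.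

Step 8
Reactants: 15 2-[(1R)-1,3-dimethyl-4-oxo-2-(prop-2-en-1-yl)cyclohex-2-en-1-yl]acetaldehyde; 16 2-methylbut-2-ene
Product: 17 2-[(1R)-1,3-dimethyl-2-(3-methylbut-2-en-1-yl)-4-oxocyclohex-2-en-1-yl]acetaldehyde
Conditions: second-generation Ru benzylidene catalyst (Grubbs II, 5 mol%), 2-methylbut-2-ene (excess), CH2Cl2, 35 °C
Reagents that add atoms: 2-methylbut-2-ene (CC=C(C)C)
Why: Olefin cross-metathesis of the only terminal alkene with 2-methylbut-2-ene turns allyl into prenyl, the tetrasubstituted enone alkene being inert to the carbene and the aldehyde tolerated.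

Step 9
Reactants: 17 2-[(1R)-1,3-dimethyl-2-(3-methylbut-2-en-1-yl)-4-oxocyclohex-2-en-1-yl]acetaldehyde
Product: 18 8α-hydroxyeudesma-4,11-dien-3-one
Conditions: Me2AlCl (2.5 equiv), CH2Cl2, −78 → −20 °C; aq. Rochelle salt
Reagents that add atoms: none
Why: Me2AlCl binds the C8 aldehyde, and C7 of the trisubstituted alkene adds to C8 while a hydrogen of a C11 methyl group passes to oxygen through a six-membered chair-like array, so that C7–C8 forms and the alkene moves to C11=C12. The closest known reaction type is the Lewis-acid-promoted type I intramolecular carbonyl-ene cyclisation of citronellal to isopulegol. Ring B closes in the six-membered mode with the carbonyl oxygen and C11 both outside the new ring (exo to C=O and to the alkene), since attack through C11 would need a seven-membered ring and positive character on the secondary C7. C8 is set by the chair in which the complexed oxygen is equatorial and away from the axial C10 methyl (8α-OH), and C7 by the equatorial position of the developing isopropenyl group (7β, trans to O8). Both centres are erased later, so only chemoselectivity is needed: the aldehyde is the only strong enophile, the prenyl group is the only electron-rich ene donor (the ring A alkene is an electron-poor enone), and the excess of the proton-scavenging aluminium reagent saturates the enone oxygen without opening a reaction channel there.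

Step 10
Reactants: 18 8α-hydroxyeudesma-4,11-dien-3-one
Product: 19 8α-(tert-butyldimethylsilyloxy)eudesma-4,11-dien-3-one
Conditions: TBSCl, imidazole, DMF, rt
Reagents that add atoms: tert-butyldimethylsilyl chloride (CC(C)(C)[Si](C)(C)Cl)
Why: Imidazole-promoted silylation of the equatorial secondary alcohol keeps O8 inert through the dissolving-metal, hydride and acylation steps.

Step 11
Reactants: 19 8α-(tert-butyldimethylsilyloxy)eudesma-4,11-dien-3-one
Product: 21 8α-(tert-butyldimethylsilyloxy)-3-(trimethylsilyloxy)-5α-eudesma-3,11-diene, via lithium enolate 20 (not isolated)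
Conditions: Li (2.1 equiv), NH3(l)/THF, t-BuOH (1.0 equiv), −78 °C; evaporate NH3; TMSCl, Et3N, THF, −20 °C → rt
Reagents that add atoms: chlorotrimethylsilane (C[Si](C)(C)Cl)
Why: In this Birch-type dissolving-metal reduction of the enone, axial protonation at C5 should give the trans-fused decalin (5α-H, anti to the C10 methyl), and the regiodefined C3–C4 lithium enolate is trapped on oxygen (reductive silylation), while the isolated isopropenyl group and the silyl ether are not reduced.

Step 12
Reactants: 21 8α-(tert-butyldimethylsilyloxy)-3-(trimethylsilyloxy)-5α-eudesma-3,11-diene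
Product: 24 8α-(tert-butyldimethylsilyloxy)-4α-hydroxy-5α-eudesm-11-en-3-one, via silyloxy epoxide 22 (not isolated), via 4α-trimethylsilyloxy ketone 23 (not isolated)
Conditions: mCPBA (1.05 equiv), NaHCO3, CH2Cl2, −20 °C; then citric acid, MeOH, rt
Reagents that add atoms: 3-chloroperbenzoic acid (OOC(=O)c1cccc(Cl)c1)
Why: In this Rubottom oxidation the electron-rich silyl enol ether should be epoxidised faster than the 1,1-disubstituted alkene and from the α-face opposite the syn-axial C10 methyl, so that epoxide opening with 1,4-silyl shift leaves 4α-O and 4β-CH3, and mild acid then removes only the tertiary TMS group.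

Step 13
Reactants: 24 8α-(tert-butyldimethylsilyloxy)-4α-hydroxy-5α-eudesm-11-en-3-one
Product: 25 8α-(tert-butyldimethylsilyloxy)-5α-eudesm-11-ene-3β,4α-diol
Conditions: NaBH4, MeOH, −20 → 0 °C
Reagents that add atoms: none
Why: Borohydride reduction by axial hydride delivery on the α-face, the β-side approach being hindered by the adjacent axial 4β-methyl group, should give the equatorial 3β-alcohol trans to the 4α-hydroxyl.

Step 14
Reactants: 25 8α-(tert-butyldimethylsilyloxy)-5α-eudesm-11-ene-3β,4α-diol; 26 angelic acid
Product: 28 3β-angeloyloxy-8α-(tert-butyldimethylsilyloxy)-5α-eudesm-11-en-4α-ol, via angelic 2,4,6-trichlorobenzoic anhydride 27 (not isolated)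
Conditions: angelic acid, 2,4,6-trichlorobenzoyl chloride, Et3N, toluene, rt; then 25, 75 °C (no DMAP)
Reagents that add atoms: angelic acid (C/C=C(/C)C(=O)O)
Why: Yamaguchi-type esterification through the mixed anhydride without a nucleophilic catalyst is a known way to make angelates without Z to E isomerisation, and only the secondary 3β-hydroxyl is acylated because the tertiary one is inert under these conditions.

Step 15
Reactants: 28 3β-angeloyloxy-8α-(tert-butyldimethylsilyloxy)-5α-eudesm-11-en-4α-ol; 29 acetic anhydride
Product: 30 4α-acetoxy-3β-angeloyloxy-8α-(tert-butyldimethylsilyloxy)-5α-eudesm-11-ene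
Conditions: Ac2O (excess), DMAP (1 equiv), Et3N, CH2Cl2, 40 °C
Reagents that add atoms: acetic anhydride (CC(=O)OC(C)=O)
Why: Steglich-type DMAP-catalysed acetylation reaches tertiary alcohols with excess anhydride, and the silyl ether, the alkene and the existing angelate (an ester that DMAP does not activate) should be unaffected.

Step 16
Reactants: 30 4α-acetoxy-3β-angeloyloxy-8α-(tert-butyldimethylsilyloxy)-5α-eudesm-11-ene
Product: 31 4α-acetoxy-3β-angeloyloxy-5α-eudesm-11-en-8α-ol
Conditions: HF·pyridine, pyridine, THF, 0 °C → rt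
Reagents that add atoms: none
Why: Buffered fluoride cleavage of the secondary TBS ether is essentially neutral and should leave both esters and the alkene in place.

Step 17
Reactants: 31 4α-acetoxy-3β-angeloyloxy-5α-eudesm-11-en-8α-ol
Product: 33 4α-acetoxy-3β-angeloyloxy-5α-eudesm-7(11)-en-8-one (the target), via isopropenyl ketone 32 (not isolated)
Conditions: Dess–Martin periodinane, NaHCO3, CH2Cl2, rt; aqueous work-up; then DBU (0.3 equiv), CH2Cl2, rt
Reagents that add atoms: none
Why: Dess–Martin oxidation gives the β,γ-unsaturated ketone, which an amidine base should isomerise through the dienolate to the conjugated isopropylidene ketone (isopulegone to pulegone type), C7 becoming sp2 and C9 enolisation touching no stereocentre because C10 is quaternary.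

Compound list
1 | 2-methylcyclohexane-1,3-dione | CC1C(=O)CCCC1=O | starting material
2 | 3-methoxy-2-methylcyclohex-2-en-1-one | COC1=C(C)C(=O)CCC1 | intermediate
3 | iodomethane | CI | starting material
4 | lithium 5-methoxy-6-methylcyclohexa-1,5-dien-1-olate (not isolated) | [Li]OC1=CCCC(OC)=C1C | intermediate
5 | 3-methoxy-2,6-dimethylcyclohex-2-en-1-one (racemic) | COC1=C(C)C(=O)C(C)CC1 | intermediate
6 | allyl chloroformate | C=CCOC(=O)Cl | starting material
7 | lithium 5-methoxy-2,6-dimethylcyclohexa-1,5-dien-1-olate (not isolated) | [Li]OC1=C(C)CCC(OC)=C1C | intermediate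
8 | allyl 5-methoxy-2,6-dimethylcyclohexa-1,5-dien-1-yl carbonate | C=CCOC(=O)OC1=C(C)CCC(OC)=C1C | intermediate
9 | (6R)-3-methoxy-2,6-dimethyl-6-(prop-2-en-1-yl)cyclohex-2-en-1-one | C=CC[C@@]1(C)CCC(OC)=C(C)C1=O | intermediate
10 | (6R)-6-(2,3-dihydroxypropyl)-3-methoxy-2,6-dimethylcyclohex-2-en-1-one (both carbinol epimers; not isolated) | OCC(O)C[C@@]1(C)CCC(OC)=C(C)C1=O | intermediate
11 | 2-[(1R)-4-methoxy-1,3-dimethyl-2-oxocyclohex-3-en-1-yl]acetaldehyde | O=CC[C@@]1(C)CCC(OC)=C(C)C1=O | intermediate
12 | (6R)-6-(2,2-dimethoxyethyl)-3-methoxy-2,6-dimethylcyclohex-2-en-1-one | COC(OC)C[C@@]1(C)CCC(OC)=C(C)C1=O | intermediate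
13 | allylmagnesium bromide | C=CC[Mg]Br | starting material
14 | (6R)-6-(2,2-dimethoxyethyl)-3-methoxy-2,6-dimethyl-1-(prop-2-en-1-yl)cyclohex-2-en-1-ol (both C1 epimers; not isolated) | COC(OC)C[C@@]1(C)CCC(OC)=C(C)C1(O)CC=C | intermediate
15 | 2-[(1R)-1,3-dimethyl-4-oxo-2-(prop-2-en-1-yl)cyclohex-2-en-1-yl]acetaldehyde | O=CC[C@@]1(C)CCC(=O)C(C)=C1CC=C | intermediate
16 | 2-methylbut-2-ene | CC=C(C)C | starting material
17 | 2-[(1R)-1,3-dimethyl-2-(3-methylbut-2-en-1-yl)-4-oxocyclohex-2-en-1-yl]acetaldehyde (ene precursor) | O=CC[C@@]1(C)CCC(=O)C(C)=C1CC=C(C)C | intermediate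
18 | 8α-hydroxyeudesma-4,11-dien-3-one (7β-isopropenyl, 10β-methyl) | O=C1CC[C@]2(C)C[C@H](O)[C@@H](C(C)=C)CC2=C1C | intermediate
19 | 8α-(tert-butyldimethylsilyloxy)eudesma-4,11-dien-3-one | O=C1CC[C@]2(C)C[C@H](O[Si](C)(C)C(C)(C)C)[C@@H](C(C)=C)CC2=C1C | intermediate
20 | lithium 8α-(tert-butyldimethylsilyloxy)-5α-eudesma-3,11-dien-3-olate (not isolated) | [Li]OC1=C(C)[C@@H]2C[C@H](C(C)=C)[C@@H](O[Si](C)(C)C(C)(C)C)C[C@@]2(C)CC1 | intermediate
21 | 8α-(tert-butyldimethylsilyloxy)-3-(trimethylsilyloxy)-5α-eudesma-3,11-diene | C[Si](C)(C)OC1=C(C)[C@@H]2C[C@H](C(C)=C)[C@@H](O[Si](C)(C)C(C)(C)C)C[C@@]2(C)CC1 | intermediate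
22 | 3α,4α-epoxy-8α-(tert-butyldimethylsilyloxy)-3β-(trimethylsilyloxy)-5α-eudesm-11-ene (not isolated) | C[Si](C)(C)O[C@@]12CC[C@]3(C)C[C@H](O[Si](C)(C)C(C)(C)C)[C@@H](C(C)=C)C[C@H]3[C@]1(C)O2 | intermediate
23 | 8α-(tert-butyldimethylsilyloxy)-4α-(trimethylsilyloxy)-5α-eudesm-11-en-3-one (not isolated) | O=C1CC[C@]2(C)C[C@H](O[Si](C)(C)C(C)(C)C)[C@@H](C(C)=C)C[C@H]2[C@]1(C)O[Si](C)(C)C | intermediate
24 | 8α-(tert-butyldimethylsilyloxy)-4α-hydroxy-5α-eudesm-11-en-3-one | O=C1CC[C@]2(C)C[C@H](O[Si](C)(C)C(C)(C)C)[C@@H](C(C)=C)C[C@H]2[C@]1(C)O | intermediate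
25 | 8α-(tert-butyldimethylsilyloxy)-5α-eudesm-11-ene-3β,4α-diol | O[C@H]1CC[C@]2(C)C[C@H](O[Si](C)(C)C(C)(C)C)[C@@H](C(C)=C)C[C@H]2[C@]1(C)O | intermediate
26 | angelic acid, (2Z)-2-methylbut-2-enoic acid | C/C=C(/C)C(=O)O | starting material
27 | angelic 2,4,6-trichlorobenzoic anhydride (not isolated) | C/C=C(/C)C(=O)OC(=O)c1c(Cl)cc(Cl)cc1Cl | intermediate
28 | 3β-angeloyloxy-8α-(tert-butyldimethylsilyloxy)-5α-eudesm-11-en-4α-ol | C/C=C(/C)C(=O)O[C@H]1CC[C@]2(C)C[C@H](O[Si](C)(C)C(C)(C)C)[C@@H](C(C)=C)C[C@H]2[C@]1(C)O | intermediate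
29 | acetic anhydride | CC(=O)OC(C)=O | starting material
30 | 4α-acetoxy-3β-angeloyloxy-8α-(tert-butyldimethylsilyloxy)-5α-eudesm-11-ene | C/C=C(/C)C(=O)O[C@H]1CC[C@]2(C)C[C@H](O[Si](C)(C)C(C)(C)C)[C@@H](C(C)=C)C[C@H]2[C@]1(C)OC(C)=O | intermediate
31 | 4α-acetoxy-3β-angeloyloxy-5α-eudesm-11-en-8α-ol | C/C=C(/C)C(=O)O[C@H]1CC[C@]2(C)C[C@H](O)[C@@H](C(C)=C)C[C@H]2[C@]1(C)OC(C)=O | intermediate
32 | 4α-acetoxy-3β-angeloyloxy-5α-eudesm-11-en-8-one (7β-isopropenyl; not isolated) | C/C=C(/C)C(=O)O[C@H]1CC[C@]2(C)CC(=O)[C@@H](C(C)=C)C[C@H]2[C@]1(C)OC(C)=O | intermediate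
33 | 4α-acetoxy-3β-angeloyloxy-5α-eudesm-7(11)-en-8-one; (1S,2S,4aR,8aR)-1-acetoxy-1,4a-dimethyl-6-oxo-7-(propan-2-ylidene)decahydronaphthalen-2-yl (2Z)-2-methylbut-2-enoate | C/C=C(/C)C(=O)O[C@H]1CC[C@]2(C)CC(=O)C(=C(C)C)C[C@H]2[C@]1(C)OC(C)=O | target

Total step count: 17. Longest linear sequence: 17 steps (1 to 33; the route is fully linear).

Steps most likely to fail

Step 9 (key step). The Lewis acid may be held by the more basic ring A enone oxygen, so that closure is slow and acid-promoted migration of the C6–C7 alkene into conjugation with the enone, or chloride capture at C11, overtakes the hydrogen transfer. The fallback forms the same C7–C8 bond by an intramolecular Hosomi–Sakurai allylation instead of an ene reaction. It sets out from the allyl enone aldehyde 15. Cross-metathesis with trimethyl(2-methylallyl)silane (Grubbs II, CH2Cl2, 40 °C) should give the allylsilane 2-[(1R)-1,3-dimethyl-2-[3-methyl-4-(trimethylsilyl)but-2-en-1-yl]-4-oxocyclohex-2-en-1-yl]acetaldehyde F1 as an E/Z mixture. BF3·OEt2 in CH2Cl2 at −78 °C should then make C7 attack the aldehyde with loss of silicon from C12; this is irreversible, needs one equivalent of a mild Lewis acid, and gives the isopropenyl carbinol. The fallback comes back to the route at 18.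

Step 15. The hindered tertiary hydroxyl may acetylate incompletely, or under forcing the angeloyl group may migrate from O3 to O4 and the freed secondary hydroxyl be acetylated instead. The fallback installs the acetate before C3 is reduced, when the tertiary hydroxyl sits next to a flat carbonyl. It sets out from ketol 24. Ac2O, DMAP and Et3N should give 4α-acetoxy-8α-(tert-butyldimethylsilyloxy)-5α-eudesm-11-en-3-one F2. NaBH4 with CeCl3·7H2O in MeOH at −78 °C and an acetic acid quench should give 4α-acetoxy-8α-(tert-butyldimethylsilyloxy)-5α-eudesm-11-en-3β-ol F3. Acylation of F3 with the mixed anhydride 27 (toluene, 75 °C, no DMAP) comes back to the route at 30.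

Step 12. The silyl enol ether may be hydrolysed by the carboxylic acid that forms, or the isopropenyl group may be epoxidised in competition. The fallback oxidises the enolate instead of the enol ether. It sets out from 21: MeLi in THF at 0 °C regenerates the lithium enolate 20, and 2-(phenylsulfonyl)-3-phenyloxaziridine (Davis oxaziridine) at −78 °C should hydroxylate it from the same α-face without touching the alkene. This comes back to the route at 24 and makes no compound outside the compound list.

Further compounds
F1 | step 9 | 2-[(1R)-1,3-dimethyl-2-[3-methyl-4-(trimethylsilyl)but-2-en-1-yl]-4-oxocyclohex-2-en-1-yl]acetaldehyde (E/Z mixture) | O=CC[C@@]1(C)CCC(=O)C(C)=C1CC=C(C)C[Si](C)(C)C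
F2 | step 15 | 4α-acetoxy-8α-(tert-butyldimethylsilyloxy)-5α-eudesm-11-en-3-one | O=C1CC[C@]2(C)C[C@H](O[Si](C)(C)C(C)(C)C)[C@@H](C(C)=C)C[C@H]2[C@]1(C)OC(C)=O
F3 | step 15 | 4α-acetoxy-8α-(tert-butyldimethylsilyloxy)-5α-eudesm-11-en-3β-ol | O[C@H]1CC[C@]2(C)C[C@H](O[Si](C)(C)C(C)(C)C)[C@@H](C(C)=C)C[C@H]2[C@]1(C)OC(C)=O
F0 | step 12 | none | none
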